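Halimane numbering is used (ring A: C1–C5 and C10; ring B: C5–C10). The route rests on opening ring A at C1–C2 and C5–C10: ring A is a cyclohexene whose only double bond, C1=C10, starts at the ring fusion and adjoins an unsubstituted C2H2, the imprint of a diene–alkyne [4+2] adduct. A rhodium-catalysed intramolecular [4+2] of an acyclic dienyne closes rings A and B in one operation, leaves C1=C10 in place and sets C5 from C8/C9; C4 is quaternised afterwards. The precursor carries a terminal alkyne (C1≡C10) on quaternary C9, a four-carbon tether (C6–C9) and a 2-methoxycarbonyl-1,3-diene (C2=C3–C4=C5); it arises by Eschenmoser–Tanabe fragmentation of a cycloheptenone.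

Key step: step 9

Remark: 1 and 16 are taken as purchasable (otherwise each is reached by known chemistry from a catalogue compound); the side chain is C11–C16, and C17 and C20 are the methyls on C8 and C9.

Step 1
Reactants: 1 2-methylcyclohept-2-en-1-one; 2 methylmagnesium bromide; 3 chlorotrimethylsilane
Product: 5 trimethyl{[(3R)-2,3-dimethylcyclohept-1-en-1-yl]oxy}silane, via bromomagnesium enolate 4 (not isolated)
Conditions: MeMgBr, Cu(OTf)2 (3 mol %), chiral imidazolinium salt (N-heterocyclic carbene precursor, 4 mol %; enantiomer that gives the 3R centre), Et2O, −30 °C; then Me3SiCl, Et3N, HMPA, −30 °C to rt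
Reagents that add atoms: methylmagnesium bromide C[Mg]Br; chlorotrimethylsilane C[Si](C)(C)Cl
Why: Copper-catalysed asymmetric conjugate addition of a Grignard reagent to an α-substituted cyclic enone: the chiral carbene–copper complex selects the enone face and sets C8 (3R), and O-silylation of the magnesium enolate fixes the enolate regiochemistry at C9 for the next step.

Step 2
Reactants: 5 trimethyl{[(3R)-2,3-dimethylcyclohept-1-en-1-yl]oxy}silane; 6 but-3-en-2-one
Product: 7 (2S,3R)-2,3-dimethyl-2-(3-oxobutyl)cycloheptan-1-one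
Conditions: BF3·OEt2, i-PrOH, CH2Cl2, −78 °C
Reagents that add atoms: but-3-en-2-one C=CC(C)=O
Why: Mukaiyama–Michael addition: the BF3-activated enone is attacked by C9 of the tetrasubstituted enol ether on the face anti to the adjacent C8 methyl (held pseudoaxial by A(1,2) strain), which sets the quaternary C9 with the two methyls cis, and i-PrOH takes up the silyl group.

Step 3
Reactants: 7 (2S,3R)-2,3-dimethyl-2-(3-oxobutyl)cycloheptan-1-one; 8 triethyl phosphonoacetate
Product: 9 ethyl (2E)-5-[(1S,2R)-1,2-dimethyl-7-oxocycloheptyl]-3-methylpent-2-enoate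
Conditions: (EtO)2P(O)CH2CO2Et (1.3 equiv), NaH (1.2 equiv), THF, 0 to 40 °C
Reagents that add atoms: triethyl phosphonoacetate CCOC(=O)CP(=O)(OCC)OCC
Why: Horner–Wadsworth–Emmons olefination: the unhindered methyl ketone reacts while the ring ketone next to quaternary C9 does not, and the stabilised phosphonate should favour the E-enoate (C12 trans to the ester), the Z isomer being removed by chromatography.

Step 4
Reactants: 9 ethyl (2E)-5-[(1S,2R)-1,2-dimethyl-7-oxocycloheptyl]-3-methylpent-2-enoate
Product: 10 ethyl (2E)-5-[(1S,2R)-1,2-dimethyl-7-oxocyclohept-5-en-1-yl]-3-methylpent-2-enoate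
Conditions: IBX (2-iodoxybenzoic acid, 1.3 equiv), 4-methoxypyridine N-oxide, DMSO, 25 °C
Reagents that add atoms: none
Why: IBX dehydrogenation of a ketone through its enol: only C1 can enolise because C9 is quaternary, so the C1=C5 enone is the only possible regioisomer and the enoate is inert.

Step 5
Reactants: 10 ethyl (2E)-5-[(1S,2R)-1,2-dimethyl-7-oxocyclohept-5-en-1-yl]-3-methylpent-2-enoate; 11 tert-butyl hydroperoxide
Product: 12 ethyl (2E)-5-[(3S,4R)-3,4-dimethyl-2-oxo-8-oxabicyclo[5.1.0]octan-3-yl]-3-methylpent-2-enoate (the 5,6-epoxide of 10 as an epoxide-diastereomer mixture)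
Conditions: t-BuOOH, DBU, CH2Cl2, 0 °C to rt
Reagents that add atoms: tert-butyl hydroperoxide CC(C)(C)OO
Why: Weitz–Scheffer nucleophilic epoxidation: the hydroperoxide anion adds to the ring enone and not to the β,β-disubstituted enoate, and the configuration of the two epoxide carbons is immaterial because both become achiral in step 6.

Step 6
Reactants: 12 the epoxy ketone; 13 4-methylbenzenesulfonohydrazide
Product: 15 ethyl (2E,6S,7R)-6-ethynyl-3,6,7-trimethyl-10-oxodec-2-enoate, via tosylhydrazone 14 (not isolated)
Conditions: TsNHNH2 (1.05 equiv), AcOH/CH2Cl2, −20 °C to rt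
Reagents that add atoms: none
Why: Eschenmoser–Tanabe fragmentation: the epoxy tosylhydrazone opens to an alkoxy azoalkene that fragments with loss of sulfinate and N2, so that C10–C1 becomes the terminal alkyne and C5 the aldehyde while C8 and C9 are untouched.

Step 7
Reactants: 15 ethyl (2E,6S,7R)-6-ethynyl-3,6,7-trimethyl-10-oxodec-2-enoate; 16 methyl 2-[bis(2,2,2-trifluoroethoxy)phosphoryl]-2-bromoacetate
Product: 17 12-ethyl 1-methyl (2E,6R,7S,10E)-2-bromo-7-ethynyl-6,7,10-trimethyldodeca-2,10-dienedioate
Conditions: (CF3CH2O)2P(O)CHBrCO2Me, t-BuOK, 18-crown-6, THF, −78 °C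
Reagents that add atoms: methyl 2-[bis(2,2,2-trifluoroethoxy)phosphoryl]-2-bromoacetate COC(=O)C(Br)P(=O)(OCC(F)(F)F)OCC(F)(F)F
Why: Horner–Wadsworth–Emmons olefination with a Still–Gennari-type bis(trifluoroethyl) α-bromophosphonoacetate: fast, irreversible elimination under kinetic control should give the (E)-α-bromoenoate, in which the C6 chain is cis to CO2Me.

Step 8
Reactants: 17 the (E)-α-bromoenoate; 18 tributyl(ethenyl)stannane
Product: 19 12-ethyl 1-methyl (2Z,6R,7S,10E)-2-ethenyl-7-ethynyl-6,7,10-trimethyldodeca-2,10-dienedioate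
Conditions: Pd2(dba)3 (zerovalent palladium, 2.5 mol %), AsPh3 (20 mol %), NMP, 40 °C
Reagents that add atoms: tributyl(ethenyl)stannane C=C[Sn](CCCC)(CCCC)CCCC
Why: Stille coupling: oxidative addition, transmetallation and reductive elimination proceed with retention of alkene geometry, so the vinyl group ends up trans to the C6 chain (tether on the outside of the diene), and the copper-free neutral conditions spare the terminal alkyne.

Step 9
Reactants: 19 the dienyne
Product: 20 methyl (5S,6R,8aR)-5-[(3E)-5-ethoxy-3-methyl-5-oxopent-3-en-1-yl]-5,6-dimethyl-3,5,6,7,8,8a-hexahydronaphthalene-1-carboxylate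
Conditions: [Rh(cod)Cl]2 (5 mol %), AgSbF6 (10 mol %), ClCH2CH2Cl (0.01 M), 25–60 °C, argon; used at once
Reagents that add atoms: none
Why: Cationic monovalent rhodium binds the alkyne and the diene, oxidative cyclisation joins C5 to C10 to give a trivalent rhodacycle carrying an η3-allyl unit (C4–C3–C2), and reductive elimination then joins C1 to C2, so both σ-bonds of the formal [4+2] are made and C1=C10 is left exactly where the target has it. The closest known reaction type is the rhodium-catalysed intramolecular [4+2] cycloaddition of unactivated dienynes, the metal-mediated counterpart of an intramolecular Diels–Alder reaction of an alkyne. Ring B closes by the C5–C10 bond through the four-carbon tether (six-membered, exo with respect to both the alkyne and the diene), and ring A closes by the C1–C2 bond as the six-membered cycloaddition ring (diene C2–C5 plus C1 and C10). The only new stereocentre, C5, is controlled by C8 and C9: in the chair-like tether the C8 methyl and the C11 chain lie equatorial and the C9 methyl axial, the diene must leave C5 equatorially, and H5 therefore ends up axial and syn to the C9 methyl (8aR). The step needs cycloaddition to outrun alkyne oligomerisation and diene dimerisation, which high dilution, the neopentyl-type alkyne and the tether-outside (2Z) diene geometry should secure, and the air-sensitive 1,4-diene is carried on immediately.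

Step 10
Reactants: 20 the cycloadduct; 21 iodomethane
Product: 23 methyl (1S,5S,6R,8aR)-5-[(3E)-5-ethoxy-3-methyl-5-oxopent-3-en-1-yl]-1,5,6-trimethyl-1,2,3,5,6,7,8,8a-octahydronaphthalene-1-carboxylate, via lithium ester enolate 22 (not isolated)
Conditions: LiBH(s-Bu)3 (1.1 equiv), THF, −78 °C; then MeI, DMPU, −78 to 0 °C
Reagents that add atoms: iodomethane CI
Why: Reductive alkylation of an enoate: LiBH(s-Bu)3 adds hydride to C3 of the β-monosubstituted ring enoate (the β,β-disubstituted side-chain enoate is inert), and MeI should then attack the C4 ester enolate on the face of H5, anti to the C5–C6 bond that A(1,3) strain pushes out of the enolate plane (equatorial attack on ring A), which sets C4 with methyl cis to H5 (1S).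

Step 11
Reactants: 23 the diester
Product: 24 methyl (1S,5S,6R,8aR)-5-[(3E)-5-hydroxy-3-methylpent-3-en-1-yl]-1,5,6-trimethyl-1,2,3,5,6,7,8,8a-octahydronaphthalene-1-carboxylate
Conditions: i-Bu2AlH (2.2 equiv), CH2Cl2, −78 °C; aq. potassium sodium tartrate
Reagents that add atoms: none
Why: Ester reduction with i-Bu2AlH: the conjugated side-chain ester is reduced in 1,2 fashion to the E-allylic alcohol at −78 °C, while the α-quaternary (neopentyl-type) C4 methyl ester is far slower and survives.

Step 12
Reactants: 24 the allylic alcohol; 11 tert-butyl hydroperoxide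
Product: 25 methyl (1S,5S,6R,8aR)-5-{2-[(2S,3S)-3-(hydroxymethyl)-2-methyloxiran-2-yl]ethyl}-1,5,6-trimethyl-1,2,3,5,6,7,8,8a-octahydronaphthalene-1-carboxylate
Conditions: Ti(OiPr)4 (10 mol %), L-(+)-diisopropyl tartrate (12 mol %), t-BuOOH, 4 Å molecular sieves, CH2Cl2, −20 °C
Reagents that add atoms: tert-butyl hydroperoxide CC(C)(C)OO
Why: Katsuki–Sharpless asymmetric epoxidation: the titanium–L-(+)-tartrate complex delivers oxygen to one face of the E-allylic alcohol under reagent control to give the (2S,3S)-epoxy alcohol (13S,14S), and the isolated C1=C10 alkene, not being an allylic alcohol, does not react.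

Compound list
1 | 2-methylcyclohept-2-en-1-one | CC1=CCCCCC1=O | starting material
2 | methylmagnesium bromide | C[Mg]Br | starting material
3 | chlorotrimethylsilane | C[Si](C)(C)Cl | starting material
4 | bromomagnesium (3R)-2,3-dimethylcyclohept-1-en-1-olate | Br[Mg]OC1=C(C)[C@H](C)CCCC1 | intermediate (not isolated)
5 | trimethyl{[(3R)-2,3-dimethylcyclohept-1-en-1-yl]oxy}silane | C[Si](C)(C)OC1=C(C)[C@H](C)CCCC1 | intermediate
6 | but-3-en-2-one | C=CC(C)=O | starting material
7 | (2S,3R)-2,3-dimethyl-2-(3-oxobutyl)cycloheptan-1-one | O=C1CCCC[C@@H](C)[C@]1(C)CCC(C)=O | intermediate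
8 | triethyl phosphonoacetate | CCOC(=O)CP(=O)(OCC)OCC | starting material
9 | ethyl (2E)-5-[(1S,2R)-1,2-dimethyl-7-oxocycloheptyl]-3-methylpent-2-enoate | O=C1CCCC[C@@H](C)[C@]1(C)CC/C(C)=C/C(=O)OCC | intermediate
10 | ethyl (2E)-5-[(1S,2R)-1,2-dimethyl-7-oxocyclohept-5-en-1-yl]-3-methylpent-2-enoate | O=C1C=CCC[C@@H](C)[C@]1(C)CC/C(C)=C/C(=O)OCC | intermediate
11 | tert-butyl hydroperoxide | CC(C)(C)OO | starting material
12 | ethyl (2E)-5-[(3S,4R)-3,4-dimethyl-2-oxo-8-oxabicyclo[5.1.0]octan-3-yl]-3-methylpent-2-enoate (5,6-epoxide of 10; epoxide configuration not controlled) | O=C1C2OC2CC[C@@H](C)[C@]1(C)CC/C(C)=C/C(=O)OCC | intermediate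
13 | 4-methylbenzenesulfonohydrazide | Cc1ccc(cc1)S(=O)(=O)NN | starting material
14 | tosylhydrazone of 12 | Cc1ccc(cc1)S(=O)(=O)NN=C1C2OC2CC[C@@H](C)[C@]1(C)CC/C(C)=C/C(=O)OCC | intermediate (not isolated)
15 | ethyl (2E,6S,7R)-6-ethynyl-3,6,7-trimethyl-10-oxodec-2-enoate | O=CCC[C@@H](C)[C@](C#C)(C)CC/C(C)=C/C(=O)OCC | intermediate
16 | methyl 2-[bis(2,2,2-trifluoroethoxy)phosphoryl]-2-bromoacetate | COC(=O)C(Br)P(=O)(OCC(F)(F)F)OCC(F)(F)F | starting material
17 | 12-ethyl 1-methyl (2E,6R,7S,10E)-2-bromo-7-ethynyl-6,7,10-trimethyldodeca-2,10-dienedioate | COC(=O)/C(Br)=C\CC[C@@H](C)[C@](C#C)(C)CC/C(C)=C/C(=O)OCC | intermediate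
18 | tributyl(ethenyl)stannane | C=C[Sn](CCCC)(CCCC)CCCC | starting material
19 | 12-ethyl 1-methyl (2Z,6R,7S,10E)-2-ethenyl-7-ethynyl-6,7,10-trimethyldodeca-2,10-dienedioate | C=C/C(C(=O)OC)=C/CC[C@@H](C)[C@](C#C)(C)CC/C(C)=C/C(=O)OCC | intermediate
20 | methyl (5S,6R,8aR)-5-[(3E)-5-ethoxy-3-methyl-5-oxopent-3-en-1-yl]-5,6-dimethyl-3,5,6,7,8,8a-hexahydronaphthalene-1-carboxylate | COC(=O)C1=CCC=C2[C@H]1CC[C@@H](C)[C@]2(C)CC/C(C)=C/C(=O)OCC | intermediate
21 | iodomethane | CI | starting material
22 | lithium enolate of the C4 methyl ester formed by hydride addition to C3 of 20 | [Li]OC(OC)=C1CCC=C2[C@H]1CC[C@@H](C)[C@]2(C)CC/C(C)=C/C(=O)OCC | intermediate (not isolated)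
23 | methyl (1S,5S,6R,8aR)-5-[(3E)-5-ethoxy-3-methyl-5-oxopent-3-en-1-yl]-1,5,6-trimethyl-1,2,3,5,6,7,8,8a-octahydronaphthalene-1-carboxylate | COC(=O)[C@@]1(C)CCC=C2[C@H]1CC[C@@H](C)[C@]2(C)CC/C(C)=C/C(=O)OCC | intermediate
24 | methyl (1S,5S,6R,8aR)-5-[(3E)-5-hydroxy-3-methylpent-3-en-1-yl]-1,5,6-trimethyl-1,2,3,5,6,7,8,8a-octahydronaphthalene-1-carboxylate | COC(=O)[C@@]1(C)CCC=C2[C@H]1CC[C@@H](C)[C@]2(C)CC/C(C)=C/CO | intermediate
25 | methyl (1S,5S,6R,8aR)-5-{2-[(2S,3S)-3-(hydroxymethyl)-2-methyloxiran-2-yl]ethyl}-1,5,6-trimethyl-1,2,3,5,6,7,8,8a-octahydronaphthalene-1-carboxylate | COC(=O)[C@@]1(C)CCC=C2[C@H]1CC[C@@H](C)[C@]2(C)CC[C@]1(C)O[C@H]1CO | target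

Total step count: 12. Longest linear sequence: 12 steps (from 1).

Steps most likely to fail

Step 9. The terminal alkyne may be diverted by the rhodium catalyst (acetylide or vinylidene formation, oligomerisation) faster than it cyclises onto the electron-poor diene, and the alternative chair of the tether may leak the C5 epimer. The fallback sets out from 19: the alkyne is capped with NBS and catalytic AgNO3 in acetone to give the 1-bromoalkyne F1, alkynyl halides being established partners in rhodium-catalysed intramolecular [4+2] cycloaddition. Cycloaddition under the same cationic rhodium catalysis should give the C1-bromo diene F2, and hydrodebromination with Pd(PPh3)4 (zerovalent palladium) and Bu3SnH returns to the route at 20.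

Step 10. Facial selectivity in the methylation of the half-chair ester enolate may be poor, because axial attack anti to H5 meets only one syn-axial hydrogen; the enolate may also add to unreduced enoate. The fallback sets out from 20: LiN(SiMe3)2 with HMPA in THF at −78 °C removes a doubly allylic C2 proton and gives a flat, fully conjugated trienolate. C6 stands clearly below the ring-A plane of this enolate, so MeI should add at C4 on the H5 face to give the ring-A 1,3-diene ester F3. Diimide (2-nitrobenzenesulfonylhydrazide, Et3N, CH2Cl2) then reduces only the cis-disubstituted C2=C3 bond and returns to the route at 23.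

Step 6. Hydrazone formation at the ketone flanked by quaternary C9 may be slow, and the aldehyde product may be lost by acid-mediated condensation with the sulfonyl hydrazide. The fallback sets out from 12: condensation with 1-amino-2-phenylaziridine gives the aziridinyl hydrazone F4, which is isolated and fragmented thermally under neutral conditions (toluene, 110 °C) with loss of styrene and N2, returning to the route at 15.

Further compounds
F1 | step 9 | 12-ethyl 1-methyl (2Z,6R,7S,10E)-7-(bromoethynyl)-2-ethenyl-6,7,10-trimethyldodeca-2,10-dienedioate | C=C/C(C(=O)OC)=C/CC[C@@H](C)[C@](C#CBr)(C)CC/C(C)=C/C(=O)OCC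
F2 | step 9 | C1-bromo analogue of 20 (4-bromo in naphthalene numbering; C5, C8 and C9 as in 20) | COC(=O)C1=CCC(Br)=C2[C@H]1CC[C@@H](C)[C@]2(C)CC/C(C)=C/C(=O)OCC
F3 | step 10 | methyl (1S,5S,6R,8aR)-5-[(3E)-5-ethoxy-3-methyl-5-oxopent-3-en-1-yl]-1,5,6-trimethyl-1,5,6,7,8,8a-hexahydronaphthalene-1-carboxylate | COC(=O)[C@@]1(C)C=CC=C2[C@H]1CC[C@@H](C)[C@]2(C)CC/C(C)=C/C(=O)OCC
F4 | step 6 | N-(2-phenylaziridin-1-yl)imine of 12 | c1ccccc1C1CN1N=C1C2OC2CC[C@@H](C)[C@]1(C)CC/C(C)=C/C(=O)OCC
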